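**Retrosynthetic overview**
- Target: 13,14-dihydro-19(R)-hydroxy-PGE2, (5Z)-7-[(1R,2R,3R)-2-[(3S,7R)-3,7-dihydroxyoctyl]-3-hydroxy-5-oxocyclopentyl]hept-5-enoic acid. Endgame: ester hydrolysis ⇐ desilylation ⇐ Lindlar semihydrogenation of a 5,6-alkyne ⇐ Barton–McCombie removal of a C7 hydroxyl.
- Key disconnections C12–C13 and C7–C8, made in one flask: organocopper Michael-type 1,4-addition of the ω-chain to (R)-4-silyloxycyclopent-2-enone, then intermolecular aldol of the enolate with the C1–C7 ynal (C11 directs C12, C12 directs C8, all trans).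
- ω-Chain iodide (C13–C20): C19 from (R)-butane-1,3-diol, C15 from (S)-epichlorohydrin, joined by two CuI-catalysed Grignard epoxide openings; C13 from a vinyl group by ozonolysis.
- α-Chain ynal (C1–C7): hex-5-ynoic acid plus formaldehyde, esterification, oxidation.
- Rings: the only ring (the cyclopentanone) is bought in as the enone; no ring-forming step occurs.

Assumption: (R)-4-(tert-butyldimethylsilyloxy)cyclopent-2-en-1-one is taken as a purchasable bulk prostaglandin building block. TBS = tert-butyldimethylsilyl, TBSO = tert-butyldimethylsilyloxy.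

**Route**

Step 1
Reactants: 1 (R)-butane-1,3-diol
Product: 2 (3R)-3-hydroxybutyl 4-methylbenzenesulfonate
Conditions: TsCl (1.0 equiv), Et3N, DMAP (cat.), CH2Cl2, −10 → 0 °C
Reagents that add atoms: p-toluenesulfonyl chloride, Cc1ccc(cc1)S(=O)(=O)Cl
Why: Selective O-sulfonylation of the unhindered primary hydroxyl of a 1,3-diol; the C19 stereocentre is bought in and untouched.

Step 2
Reactants: 2 (3R)-3-hydroxybutyl 4-methylbenzenesulfonate
Product: 3 (3R)-3-(TBSO)butyl 4-methylbenzenesulfonate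
Conditions: TBSCl, imidazole, DMF, rt
Reagents that add atoms: tert-butyldimethylsilyl chloride, CC(C)(C)[Si](C)(C)Cl
Why: Standard imidazole-promoted silyl ether formation on a secondary alcohol; the primary tosylate is inert under these conditions.

Step 3
Reactants: 3 (3R)-3-(TBSO)butyl 4-methylbenzenesulfonate
Product: 4 {[(2R)-4-bromobutan-2-yl]oxy}(tert-butyl)dimethylsilane
Conditions: LiBr, acetone, reflux
Reagents that add atoms: lithium bromide, [Li+].[Br-]
Why: Finkelstein-type SN2 displacement of a primary tosylate by bromide, remote from the stereocentre.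

Step 4
Reactants: 4 {[(2R)-4-bromobutan-2-yl]oxy}(tert-butyl)dimethylsilane; 5 (S)-epichlorohydrin
Product: 7 (2S,6R)-1-chloro-6-(TBSO)heptan-2-ol, via Grignard reagent 6 (not isolated)
Conditions: Mg, THF, rt → 40 °C; then CuI (10 mol%), 5 (1.2 equiv), THF, −40 → −20 °C
Reagents that add atoms: magnesium, [Mg] (stays only in 6)
Why: CuI-catalysed Grignard opening of the epoxide at its unsubstituted carbon forms C16–C17; the C15 stereocentre comes from (S)-epichlorohydrin and no bond to it is broken.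

Step 5
Reactants: 7 (2S,6R)-1-chloro-6-(TBSO)heptan-2-ol
Product: 8 tert-butyl(dimethyl){[(2R)-5-[(2S)-oxiran-2-yl]pentan-2-yl]oxy}silane
Conditions: K2CO3, MeOH, rt
Reagents that add atoms: none
Why: Intramolecular Williamson closure of the chlorohydrin to the terminal epoxide at the primary carbon, leaving C15 and the TBS ether unchanged.

Step 6
Reactants: 8 tert-butyl(dimethyl){[(2R)-5-[(2S)-oxiran-2-yl]pentan-2-yl]oxy}silane
Product: 9 (4S,8R)-8-(TBSO)non-1-en-4-ol
Conditions: CH2=CHMgBr (2 equiv), CuI (10 mol%), THF, −30 → 0 °C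
Reagents that add atoms: vinylmagnesium bromide, C=C[Mg]Br
Why: CuI-catalysed Grignard epoxide opening at the terminal carbon gives the homoallylic alcohol with C15 retained.

Step 7
Reactants: 9 (4S,8R)-8-(TBSO)non-1-en-4-ol
Product: 10 (4S,8R)-4,8-bis(TBSO)non-1-ene
Conditions: TBSCl, imidazole, DMF, rt → 40 °C
Reagents that add atoms: tert-butyldimethylsilyl chloride, CC(C)(C)[Si](C)(C)Cl
Why: Silyl ether formation puts the same protecting group on C15 as on C19, so one fluoride step clears both later.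

Step 8
Reactants: 10 (4S,8R)-4,8-bis(TBSO)non-1-ene
Product: 12 (3S,7R)-3,7-bis(TBSO)octan-1-ol, via ozonide 11 (not isolated)
Conditions: O3, CH2Cl2, −78 °C; then NaBH4, MeOH, −78 °C → rt
Reagents that add atoms: ozone, [O-][O+]=O
Why: Ozonolysis with reductive NaBH4 work-up cuts the terminal alkene to the primary alcohol (C13); silyl ethers and stereocentres are inert.

Step 9
Reactants: 12 (3S,7R)-3,7-bis(TBSO)octan-1-ol
Product: 13 (3S,7R)-3,7-bis(TBSO)-1-iodooctane
Conditions: I2, PPh3, imidazole, CH2Cl2, 0 °C → rt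
Reagents that add atoms: iodine, II
Why: Appel-type (Garegg–Samuelsson) iodination of a primary alcohol under neutral conditions that TBS ethers tolerate.

Step 10
Reactants: 14 hex-5-ynoic acid
Product: 16 7-hydroxyhept-5-ynoic acid, via dilithium alkynide carboxylate 15 (not isolated)
Conditions: n-BuLi (2.1 equiv), THF, −78 → 0 °C; (CH2O)n, 0 °C → rt; then aq. HCl
Reagents that add atoms: paraformaldehyde as formaldehyde, C=O; n-butyllithium, [Li]CCCC (Li stays only in 15)
Why: Hydroxymethylation of the lithium acetylide (1,2-addition to formaldehyde); the carboxylate is masked as its lithium salt and deprotonation at −78 °C outruns addition to it.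

Step 11
Reactants: 16 7-hydroxyhept-5-ynoic acid
Product: 17 methyl 7-hydroxyhept-5-ynoate
Conditions: MeOH, H2SO4 (cat.), rt → 50 °C
Reagents that add atoms: methanol, CO
Why: Fischer esterification; the propargylic alcohol and the alkyne are stable to dilute acid in methanol.

Step 12
Reactants: 17 methyl 7-hydroxyhept-5-ynoate
Product: 18 methyl 7-oxohept-5-ynoate
Conditions: Dess–Martin periodinane, CH2Cl2, 0 °C → rt; used fresh
Reagents that add atoms: none
Why: Dess–Martin oxidation of the primary propargylic alcohol stops cleanly at the ynal.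

Step 13
Reactants: 13 (3S,7R)-3,7-bis(TBSO)-1-iodooctane; 19 (R)-4-(TBSO)cyclopent-2-en-1-one; 18 methyl 7-oxohept-5-ynoate
Product: 23 methyl 7-[(1S,2R,3R)-2-[(3S,7R)-3,7-bis(TBSO)octyl]-3-(TBSO)-5-oxocyclopentyl]-7-hydroxyhept-5-ynoate (C7 epimer mixture), via alkyllithium 20 (not isolated), via alkylcopper tributylphosphine complex 21 (not isolated), via lithium enolate 22 (not isolated)
Conditions: 13, t-BuLi (2.05 equiv), Et2O, −78 °C; CuI (1.0 equiv), PBu3 (2.5 equiv), THF, −78 °C; 19 (0.95 equiv), −78 °C; 18 (1.2 equiv), −78 °C; H2O quench at −78 °C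
Reagents that add atoms: tert-butyllithium, [Li]C(C)(C)C (Li stays only in 20 and 22); CuI, [Cu]I (Cu stays only in 21); tributylphosphine, CCCCP(CCCC)CCCC (stays only in 21)
Why: Noyori three-component coupling, in which the alkylcopper adds 1,4 (Michael-type) to the enone anti to the C11 silyloxy group to set C12 and the regiodefined enolate is trapped at −78 °C by the ynal in an intermolecular aldol anti to the new chain to set C8 (all-trans ring), the C7 carbinol epimers being irrelevant.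

Step 14
Reactants: 23 methyl 7-[(1S,2R,3R)-2-[(3S,7R)-3,7-bis(TBSO)octyl]-3-(TBSO)-5-oxocyclopentyl]-7-hydroxyhept-5-ynoate
Product: 24 methyl 7-[(1S,2R,3R)-2-[(3S,7R)-3,7-bis(TBSO)octyl]-3-(TBSO)-5-oxocyclopentyl]-7-[(phenoxycarbonothioyl)oxy]hept-5-ynoate
Conditions: PhOC(S)Cl (1.5 equiv), pyridine, DMAP (cat.), CH2Cl2, 0 °C; crude used at once
Reagents that add atoms: O-phenyl chlorothionoformate, S=C(Cl)Oc1ccccc1
Why: O-Thioacylation of the secondary alcohol with a weak base at 0 °C gives the radical precursor without triggering β-elimination of the aldol or of the C11 silyloxy group.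

Step 15
Reactants: 24 methyl 7-[(1S,2R,3R)-2-[(3S,7R)-3,7-bis(TBSO)octyl]-3-(TBSO)-5-oxocyclopentyl]-7-[(phenoxycarbonothioyl)oxy]hept-5-ynoate
Product: 25 methyl 7-[(1R,2R,3R)-2-[(3S,7R)-3,7-bis(TBSO)octyl]-3-(TBSO)-5-oxocyclopentyl]hept-5-ynoate
Conditions: Bu3SnH (2 equiv), Et3B (cat.), air, toluene, 0 °C → rt
Reagents that add atoms: none
Why: Barton–McCombie deoxygenation under neutral room-temperature initiation replaces C7–O by C7–H through the propargylic radical without touching the base-sensitive β-silyloxy ketone or the C8 centre.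

Step 16
Reactants: 25 methyl 7-[(1R,2R,3R)-2-[(3S,7R)-3,7-bis(TBSO)octyl]-3-(TBSO)-5-oxocyclopentyl]hept-5-ynoate
Product: 26 methyl (5Z)-7-[(1R,2R,3R)-2-[(3S,7R)-3,7-bis(TBSO)octyl]-3-(TBSO)-5-oxocyclopentyl]hept-5-enoate
Conditions: H2 (1 atm), Pd/CaCO3 poisoned with Pb(OAc)2 (Lindlar catalyst), quinoline, EtOAc, rt, stopped at 1 equiv H2
Reagents that add atoms: none
Why: Lindlar semihydrogenation delivers H2 syn to the alkyne to give the 5Z alkene; there is no other C=C and the ketone is not reduced.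

Step 17
Reactants: 26 methyl (5Z)-7-[(1R,2R,3R)-2-[(3S,7R)-3,7-bis(TBSO)octyl]-3-(TBSO)-5-oxocyclopentyl]hept-5-enoate
Product: 27 methyl (5Z)-7-[(1R,2R,3R)-2-[(3S,7R)-3,7-dihydroxyoctyl]-3-hydroxy-5-oxocyclopentyl]hept-5-enoate
Conditions: HF·pyridine, MeCN, 0 °C → rt
Reagents that add atoms: none
Why: Buffered fluoride desilylation removes all three TBS ethers under mildly acidic conditions that do not dehydrate the β-hydroxy ketone.

Step 18
Reactants: 27 methyl (5Z)-7-[(1R,2R,3R)-2-[(3S,7R)-3,7-dihydroxyoctyl]-3-hydroxy-5-oxocyclopentyl]hept-5-enoate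
Product: 28 (5Z)-7-[(1R,2R,3R)-2-[(3S,7R)-3,7-dihydroxyoctyl]-3-hydroxy-5-oxocyclopentyl]hept-5-enoic acid (target)
Conditions: porcine liver esterase, pH 7 phosphate buffer/acetone, 30 °C
Reagents that add atoms: water, O
Why: Enzymatic ester hydrolysis at neutral pH frees the acid without the base-induced dehydration or C8 epimerisation that saponification would cause.

**Compound list**

1 | (R)-butane-1,3-diol | C[C@@H](O)CCO | starting material
2 | (3R)-3-hydroxybutyl 4-methylbenzenesulfonate | C[C@@H](O)CCOS(=O)(=O)c1ccc(C)cc1 | intermediate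
3 | (3R)-3-(TBSO)butyl 4-methylbenzenesulfonate | C[C@@H](O[Si](C)(C)C(C)(C)C)CCOS(=O)(=O)c1ccc(C)cc1 | intermediate
4 | {[(2R)-4-bromobutan-2-yl]oxy}(tert-butyl)dimethylsilane | C[C@@H](O[Si](C)(C)C(C)(C)C)CCBr | intermediate
5 | (S)-epichlorohydrin, (2S)-2-(chloromethyl)oxirane | ClC[C@@H]1CO1 | starting material
6 | [(3R)-3-(TBSO)butyl]magnesium bromide | C[C@@H](O[Si](C)(C)C(C)(C)C)CC[Mg]Br | intermediate (not isolated)
7 | (2S,6R)-1-chloro-6-(TBSO)heptan-2-ol | C[C@@H](O[Si](C)(C)C(C)(C)C)CCC[C@H](O)CCl | intermediate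
8 | tert-butyl(dimethyl){[(2R)-5-[(2S)-oxiran-2-yl]pentan-2-yl]oxy}silane | C[C@@H](O[Si](C)(C)C(C)(C)C)CCC[C@H]1CO1 | intermediate
9 | (4S,8R)-8-(TBSO)non-1-en-4-ol | C[C@@H](O[Si](C)(C)C(C)(C)C)CCC[C@H](O)CC=C | intermediate
10 | (4S,8R)-4,8-bis(TBSO)non-1-ene | C[C@@H](O[Si](C)(C)C(C)(C)C)CCC[C@H](O[Si](C)(C)C(C)(C)C)CC=C | intermediate
11 | 3-[(2S,6R)-2,6-bis(TBSO)heptyl]-1,2,4-trioxolane (ozonide of 10) | C[C@@H](O[Si](C)(C)C(C)(C)C)CCC[C@H](O[Si](C)(C)C(C)(C)C)CC1OCOO1 | intermediate (not isolated)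
12 | (3S,7R)-3,7-bis(TBSO)octan-1-ol | C[C@@H](O[Si](C)(C)C(C)(C)C)CCC[C@H](O[Si](C)(C)C(C)(C)C)CCO | intermediate
13 | (3S,7R)-3,7-bis(TBSO)-1-iodooctane | C[C@@H](O[Si](C)(C)C(C)(C)C)CCC[C@H](O[Si](C)(C)C(C)(C)C)CCI | intermediate
14 | hex-5-ynoic acid | C#CCCCC(=O)O | starting material
15 | dilithium salt of hex-5-ynoic acid (C-lithio alkynide, lithium carboxylate) | [Li]C#CCCCC(=O)O[Li] | intermediate (not isolated)
16 | 7-hydroxyhept-5-ynoic acid | OCC#CCCCC(=O)O | intermediate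
17 | methyl 7-hydroxyhept-5-ynoate | COC(=O)CCCC#CCO | intermediate
18 | methyl 7-oxohept-5-ynoate | COC(=O)CCCC#CC=O | intermediate
19 | (R)-4-(TBSO)cyclopent-2-en-1-one | O=C1C=C[C@H](O[Si](C)(C)C(C)(C)C)C1 | starting material
20 | [(3R,7R)-3,7-bis(TBSO)octyl]lithium | C[C@@H](O[Si](C)(C)C(C)(C)C)CCC[C@H](O[Si](C)(C)C(C)(C)C)CC[Li] | intermediate (not isolated)
21 | [(3S,7R)-3,7-bis(TBSO)octyl]copper tributylphosphine complex | C[C@@H](O[Si](C)(C)C(C)(C)C)CCC[C@H](O[Si](C)(C)C(C)(C)C)CC[Cu].CCCCP(CCCC)CCCC | intermediate (not isolated)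
22 | lithium (3R,4R)-3-[(3S,7R)-3,7-bis(TBSO)octyl]-4-(TBSO)cyclopent-1-en-1-olate | C[C@@H](O[Si](C)(C)C(C)(C)C)CCC[C@H](O[Si](C)(C)C(C)(C)C)CC[C@H]1[C@H](O[Si](C)(C)C(C)(C)C)CC(O[Li])=C1 | intermediate (not isolated)
23 | methyl 7-[(1S,2R,3R)-2-[(3S,7R)-3,7-bis(TBSO)octyl]-3-(TBSO)-5-oxocyclopentyl]-7-hydroxyhept-5-ynoate (C7 epimers) | C[C@@H](O[Si](C)(C)C(C)(C)C)CCC[C@H](O[Si](C)(C)C(C)(C)C)CC[C@H]1[C@H](O[Si](C)(C)C(C)(C)C)CC(=O)[C@@H]1C(O)C#CCCCC(=O)OC | intermediate
24 | methyl 7-[(1S,2R,3R)-2-[(3S,7R)-3,7-bis(TBSO)octyl]-3-(TBSO)-5-oxocyclopentyl]-7-[(phenoxycarbonothioyl)oxy]hept-5-ynoate (C7 epimers) | C[C@@H](O[Si](C)(C)C(C)(C)C)CCC[C@H](O[Si](C)(C)C(C)(C)C)CC[C@H]1[C@H](O[Si](C)(C)C(C)(C)C)CC(=O)[C@@H]1C(OC(=S)Oc2ccccc2)C#CCCCC(=O)OC | intermediate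
25 | methyl 7-[(1R,2R,3R)-2-[(3S,7R)-3,7-bis(TBSO)octyl]-3-(TBSO)-5-oxocyclopentyl]hept-5-ynoate | C[C@@H](O[Si](C)(C)C(C)(C)C)CCC[C@H](O[Si](C)(C)C(C)(C)C)CC[C@H]1[C@H](O[Si](C)(C)C(C)(C)C)CC(=O)[C@@H]1CC#CCCCC(=O)OC | intermediate
26 | methyl (5Z)-7-[(1R,2R,3R)-2-[(3S,7R)-3,7-bis(TBSO)octyl]-3-(TBSO)-5-oxocyclopentyl]hept-5-enoate | C[C@@H](O[Si](C)(C)C(C)(C)C)CCC[C@H](O[Si](C)(C)C(C)(C)C)CC[C@H]1[C@H](O[Si](C)(C)C(C)(C)C)CC(=O)[C@@H]1C/C=C\CCCC(=O)OC | intermediate
27 | methyl (5Z)-7-[(1R,2R,3R)-2-[(3S,7R)-3,7-dihydroxyoctyl]-3-hydroxy-5-oxocyclopentyl]hept-5-enoate | C[C@@H](O)CCC[C@H](O)CC[C@H]1[C@H](O)CC(=O)[C@@H]1C/C=C\CCCC(=O)OC | intermediate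
28 | (5Z)-7-[(1R,2R,3R)-2-[(3S,7R)-3,7-dihydroxyoctyl]-3-hydroxy-5-oxocyclopentyl]hept-5-enoic acid | C[C@@H](O)CCC[C@H](O)CC[C@H]1[C@H](O)CC(=O)[C@@H]1C/C=C\CCCC(=O)O | target

**Totals**
Total steps: 18. Longest linear sequence: 15 (steps 1–9, then 13–18).

**Three steps most likely to fail**

Step 13 (one-pot 1,4-addition and aldol). Risks are incomplete lithium–iodine exchange, enolate equilibration with loss of the C11 silyloxy group, and attack of the copper reagent on the ynal. The fallback sets out from 13 and 19 and separates the two bond formations. Enolate 22 is generated exactly as before but is silylated (TMSCl, Et3N, −78 °C) and isolated as {[(3R,4R)-3-[(3S,7R)-3,7-bis(TBSO)octyl]-4-(TBSO)cyclopent-1-en-1-yl]oxy}trimethylsilane F1. F1 is then joined to ynal 18 in a separate Lewis-acid Mukaiyama aldol (BF3·OEt2, CH2Cl2, −78 °C), again anti to the C12 chain, and the route is rejoined at 23.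

Step 15 (radical deoxygenation, including the preceding thioacylation). Risks are elimination of the activated aldol, [3,3] shift of the propargylic thionocarbonate, and allene formation from the propargylic radical. The fallback sets out from 17 (with 13 and 19) and never places oxygen on C7. Alcohol 17 is converted with I2, PPh3 and imidazole into methyl 7-iodohept-5-ynoate F2. Enolate 22, made from 13 and 19 as in step 13, is transmetalated with Ph3SnCl in THF/HMPA to the triphenylstannyl enolate F3 and C-alkylated with F2 at −30 °C. This gives 25 directly, where the route is rejoined.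

Step 16 (Lindlar semihydrogenation). Risks are over-reduction or Z/E scrambling on the most valuable intermediate. The fallback sets out from 17 and installs the Z alkene before the coupling. Alcohol 17 is semihydrogenated at this simple stage (H2, Pd/CaCO3 poisoned with Pb(OAc)2, quinoline) to methyl (5Z)-7-hydroxyhept-5-enoate F4, where impurities are easy to remove. F4 is converted (I2, PPh3, imidazole, 0 °C, used at once) into methyl (5Z)-7-iodohept-5-enoate F5. Alkylation of the triphenylstannyl enolate F3 (from 13 and 19 as above) with F5 at −30 °C gives 26, where the route is rejoined.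

**Further compounds**
F1 | step 13 | {[(3R,4R)-3-[(3S,7R)-3,7-bis(TBSO)octyl]-4-(TBSO)cyclopent-1-en-1-yl]oxy}trimethylsilane | C[C@@H](O[Si](C)(C)C(C)(C)C)CCC[C@H](O[Si](C)(C)C(C)(C)C)CC[C@H]1[C@H](O[Si](C)(C)C(C)(C)C)CC(O[Si](C)(C)C)=C1
F2 | step 15 | methyl 7-iodohept-5-ynoate | COC(=O)CCCC#CCI
F3 | step 15 | {[(3R,4R)-3-[(3S,7R)-3,7-bis(TBSO)octyl]-4-(TBSO)cyclopent-1-en-1-yl]oxy}triphenylstannane | C[C@@H](O[Si](C)(C)C(C)(C)C)CCC[C@H](O[Si](C)(C)C(C)(C)C)CC[C@H]1[C@H](O[Si](C)(C)C(C)(C)C)CC(O[Sn](c2ccccc2)(c2ccccc2)c2ccccc2)=C1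
F4 | step 16 | methyl (5Z)-7-hydroxyhept-5-enoate | COC(=O)CCC/C=C\CO
F5 | step 16 | methyl (5Z)-7-iodohept-5-enoate | COC(=O)CCC/C=C\CI
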